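(Readings and results stem from a simulated flask with constants of no real substance; scatter was added.)

**Following one initiator.** The product here is monomer in chains, and when you asked for a quick number, with your hunch that slow-fed east would end level with south-west, I followed one initiator molecule: it begins a chain or is wasted, and the living end then adds monomer or meets transfer agent, with a chance that I took to rise with [free monomer] against [transfer agent].

| setting | elm | alder | maple | south-west | east |
|---|---|---|---|---|---|
| free monomer | 17 mM (fed, over 4.0 d) | 17 mM (fed, over 4.0 d) | 26 mM (fed, over 4.0 d) | 17 mM (fed, over 4.0 d) | 17 mM (fed, over 6.0 d) |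
| transfer agent | 1.7 mM | 1.7 mM | 1.7 mM | 1.70 mM | 1.70 mM |
| initiator | 42 µM | 170 µM | 85 µM | 85 µM | 85 µM |
| remark | run made earlier | run made earlier | run made earlier |  |  |
| time |  |  |  | 5.0 d | 5.0 d |

| run | time / d | monomer in chains / % | free monomer / % |
|---|---|---|---|
| elm | 0.417 | 0 | 11 |
| elm | 0.625 | 0 | 14 |
| elm | 1.04 | 1 | 24 |
| elm | 1.67 | 1 | 38 |
| elm | 3.00 | 8 | 68 |
| elm | 5.00 | 7 | 90 |
| alder | 0.833 | 3 | 18 |
| alder | 1.67 | 8 | 33 |
| alder | 2.50 | 18 | 44 |
| alder | 3.00 | 21 | 53 |
| alder | 4.00 | 25 | 75 |
| alder | 5.00 | 28 | 70 |
| maple | 1.04 | 3 | 20 |
| maple | 2.08 | 5 | 46 |
| maple | 3.00 | 14 | 60 |
| maple | 4.00 | 11 | 85 |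
| maple | 5.00 | 16 | 85 |

(scatter of a reading: 1.5 percentage points)

- the average divides the monomer in chains by the number of chains begun, living and dead together
- steps that have been proposed: free monomer + initiator -> living end + monomer in chains; free monomer + living end -> monomer in chains + living end; living end + transfer agent -> dead chain; free monomer + initiator -> spent initiator
- percentages count the whole charge, also what has not yet gone in
- the earlier runs do not show the number of chains; that part of a forecast is a guess

- which of the two ends with the longer chains by the average number of monomer units in a chain (chains begun, living or dead) ("neither" if they lie within 10%) (south-west / east / neither)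
- average number of monomer units in a chain (chains begun, living or dead) at the end, south-west
- average number of monomer units in a chain (chains begun, living or dead) at the end, east

**Units per initiator.** The last alder reading gave 28.0 units per initiator, the monomer in chains at the end divided by the initiator charged. Elm, with a quarter of alder's initiator, gave 28.3, though its small reading carries the same scatter of 1.5 percentage points. By the proposed steps one chain takes one initiator, so the average length had to sit at units per initiator or above, and I took 28.0 as the floor for south-west, which has the free monomer charge and feed of those runs.

**The order.** Maple, fed at 6.50 mM d⁻¹, gave 48.9 units per initiator, and east is fed at 2.83 mM d⁻¹ against 4.25 mM d⁻¹ for south-west, so I set east shorter, against your hunch.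

**The forecast.** My reckoning gave a floor and an order, whereas the forecast named lengths: 45 for south-west and 35 for east, with south-west longer. Its ground ran: “Chain length follows free monomer while the ends live”.

**The flask.** South-west ended at 41.3 units and east at 30.4, so south-west was longer.

    free monomer + initiator → living end + monomer in chains (k = 0.00505 M⁻¹ s⁻¹)
    free monomer + living end → monomer in chains + living end, rate k2*[living end]*[free monomer] (k = 0.0726 M⁻¹ s⁻¹)
    living end + transfer agent → dead chain (kL = 0.00682 M⁻¹ s⁻¹)
    free monomer + initiator → spent initiator (k = 0.00153 M⁻¹ s⁻¹)

In south-west, initiator stood at 0%, with chains begun at 0.0652 mM and spent initiator at 0.0198 mM, and the length stood above the floor. Yet the path to spent initiator makes no difference to that length. The neighbour of south-west charged with 29 mM of free monomer gave 48.7 units per initiator and ended at a length of 63.5.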